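**Plan**

- Numbering: O1–O2–C3(CH3)(chain)–C4H2–C4a(CH3)–O5–C6(=O)–C7H2–C7a(H)–O1. Retrosynthetic cuts, in order: the C10'–C11' bond of the triene (Stille); C3–CH3 (methyl onto a ring peroxycarbenium ion); O1–C7a with O2–C3 (H2O2 stitched between a C3 ketone and a butenolide); O5–C4a (Baeyer–Villiger); then C6–C7 together with C4a–C7a (intramolecular ketene/vinyl ether [2+2]).
- Enabling feature: C6(=O)–C7H2–C7a(O)–C4a(quaternary) is the Baeyer–Villiger image of a 3-oxycyclobutanone, and the oxygenated C3 lies 1,3 to C4a across C4. A vinyl ether hung on the C3 oxygen therefore sits three atoms from a ketene carbon at C4a.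
- Forward ring order: cyclobutanone plus a temporary oxolane (key step) → γ-lactone → oxolane opened to the butenolide and C3 oxidised to the ketone → 1,2-dioxane closed by H2O2 → C3 methyl → triene.
- Stereochemistry: an (S)-epoxide from hydrolytic kinetic resolution gives a temporary C3 carbinol centre that sets C4a in the [2+2] and is then erased. C7a is set cis by the intramolecular oxa-Michael addition. C3 is set by axial attack of methyl on the chair-like peroxycarbenium ion. Alkene geometry comes from two Takai olefinations and a stereoretentive Stille coupling.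

Key step: step 7

Remark: 8, 9 and 10 are carried as mixtures of epimers at the methyl-bearing α-carbon, which becomes the trigonal ketene carbon in step 7.

**Route**

Step 1
Reactants: 1 undec-10-enal
Product: 2 (1E)-1-iodododeca-1,11-diene
Conditions: CrCl2, CHI3, THF–dioxane, 0 → 25 °C
Reagents that add atoms: iodoform, IC(I)I
Why: Takai olefination, in which the geminal dichromium reagent made from CHI3 and CrCl2 adds to the aldehyde and eliminates to the (E)-vinyl iodide while the terminal alkene stays inert.

Step 2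
Reactants: 2 (1E)-1-iodododeca-1,11-diene
Product: 3 rac-2-[(9E)-10-iododec-9-en-1-yl]oxirane
Conditions: mCPBA, NaHCO3, CH2Cl2, 0 → 25 °C
Reagents that add atoms: 3-chloroperbenzoic acid, OOC(=O)c1cccc(Cl)c1
Why: Prilezhaev epoxidation should take the monosubstituted terminal alkene in preference to the iodine-deactivated vinyl iodide and gives the epoxide as the racemate.

Step 3
Reactants: 3 rac-2-[(9E)-10-iododec-9-en-1-yl]oxirane
Product: 4 (2S)-2-[(9E)-10-iododec-9-en-1-yl]oxirane
Conditions: (S,S)-(salen)Co(OAc) (cat.; salen = N,N'-bis(3,5-di-tert-butylsalicylidene)cyclohexane-1,2-diamine dianion), H2O (0.55 equiv), THF, 0 → 25 °C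
Reagents that add atoms: none
Why: Jacobsen hydrolytic kinetic resolution, in which the catalyst enantiomer that hydrolyses the (R)-epoxide at its terminal carbon leaves the (S)-epoxide and so fixes the temporary carbinol stereocentre.

Step 4
Reactants: 4 (2S)-2-[(9E)-10-iododec-9-en-1-yl]oxirane; 5 tert-butyl propanoate
Product: 8 tert-butyl (2RS,4S,13E)-4-hydroxy-14-iodo-2-methyltetradec-13-enoate, via lithium ester enolate 6 (not isolated), via aluminium ester enolate 7 (not isolated)
Conditions: LDA, THF, −78 °C; Et2AlCl; then 4, −78 → −30 °C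
Reagents that add atoms: none
Why: Epoxide opening by an ester enolate, in which the diethylaluminium enolate attacks the terminal carbon in an SN2 manner so that the carbinol carbon keeps its (S) configuration, the tert-butyl ester resists lactonisation, and the new α-centre is left uncontrolled because it becomes trigonal in step 7.

Step 5
Reactants: 8 tert-butyl (2RS,4S,13E)-4-hydroxy-14-iodo-2-methyltetradec-13-enoate
Product: 9 tert-butyl (2RS,4S,13E)-4-(ethenyloxy)-14-iodo-2-methyltetradec-13-enoate
Conditions: Hg(OAc)2 (cat.), ethyl vinyl ether (solvent), reflux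
Reagents that add atoms: ethyl vinyl ether, C=COCC
Why: Mercury-catalysed transfer vinylation (transetherification) exchanges the ethoxy group of the vinyl ether for the secondary alkoxy group under neutral conditions and does not touch the stereocentre.

Step 6
Reactants: 9 tert-butyl (2RS,4S,13E)-4-(ethenyloxy)-14-iodo-2-methyltetradec-13-enoate
Product: 10 potassium (2RS,4S,13E)-4-(ethenyloxy)-14-iodo-2-methyltetradec-13-enoate
Conditions: KOtBu, H2O (2 equiv), Et2O, 0 → 25 °C
Reagents that add atoms: potassium tert-butoxide, CC(C)(C)[O-].[K+]; water, O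
Why: Saponification by anhydrous hydroxide (acyl–oxygen cleavage) works on tert-butyl esters and delivers the carboxylate salt, so the acid-labile vinyl ether never meets a free acid.

Step 7
Reactants: 10 potassium (2RS,4S,13E)-4-(ethenyloxy)-14-iodo-2-methyltetradec-13-enoate
Product: 13 (1S,3S,5S)-3-[(9E)-10-iododec-9-en-1-yl]-5-methyl-2-oxabicyclo[3.2.0]heptan-6-one, via acyloxypyridinium salt 11 (not isolated), via ketene 12 (not isolated)
Conditions: 2-chloro-1-methylpyridinium iodide, Et3N, MeCN, reflux, slow addition of 10 (about 0.005 M)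
Reagents that add atoms: none
Why: Triethylamine releases from the activated ester a methyl(alkyl)ketene whose electrophilic carbonyl carbon is attacked by the nucleophilic CH2 terminus of the tethered vinyl ether, and the oxocarbenium/enolate-polarised pair (asynchronous concerted [π2s+π2a] path) collapses by bonding the O-bearing vinyl carbon to the ketene α-carbon, so the CH2–C(=O) bond and the OCH–C(CH3) bond form in one event. The closest known reactions are the intramolecular ketene–alkene [2+2] cycloaddition through a three-atom tether and the intermolecular ketene–enol ether cycloaddition that gives 3-alkoxycyclobutanones. The cyclobutanone closes by the [2+2] event itself and the oxolane closes at the same moment in the fused (bicyclo[3.2.0]) mode, a five-membered ring made by bonding the two tethered termini. The ring fusion can only be cis, which fixes the quaternary C5 relative to the O-bearing bridgehead C1, and their absolute sense is dictated by the existing (S)-carbinol carbon, whose long chain should take the convex face away from the forming cyclobutanone. The step needs regioselectivity for the fused over the bridged adduct, secured by the donor oxygen (positive charge can develop only on the O-bearing carbon) and the three-atom tether, and it needs ring closure to outrun ketene dimerisation, secured by slow addition at high dilution. The concave-face diastereomer, which would carry the opposite configuration at the quaternary carbon, has to be removed by chromatography at this stage, and the vinyl iodide is inert to the ketene and to the amine.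

Step 8
Reactants: 13 (1S,3S,5S)-3-[(9E)-10-iododec-9-en-1-yl]-5-methyl-2-oxabicyclo[3.2.0]heptan-6-one
Product: 14 (3aS,5S,6aS)-5-[(9E)-10-iododec-9-en-1-yl]-6a-methyltetrahydrofuro[3,2-b]furan-2(3H)-one
Conditions: 30% H2O2, AcOH, 0 → 25 °C
Reagents that add atoms: hydrogen peroxide, OO
Why: Baeyer–Villiger oxidation, in which the fully substituted bridgehead carbon migrates with retention in preference to the CH2 group and ring strain lets the cyclobutanone react under conditions that should spare the vinyl iodide.

Step 9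
Reactants: 14 (3aS,5S,6aS)-5-[(9E)-10-iododec-9-en-1-yl]-6a-methyltetrahydrofuro[3,2-b]furan-2(3H)-one
Product: 15 (5S)-5-[(2S,11E)-12-iodo-2-(triethylsilyloxy)dodec-11-en-1-yl]-5-methylfuran-2(5H)-one
Conditions: TESOTf, Et3N, CH2Cl2, −78 → 0 °C
Reagents that add atoms: triethylsilyl trifluoromethanesulfonate, CC[Si](CC)(CC)OS(=O)(=O)C(F)(F)F
Why: Retro-oxa-Michael (E1cB-type) ring opening, in which soft enolisation of the lactone pushes out the silyl-activated β-alkoxy oxygen and traps it as the triethylsilyl ether, so the temporary oxolane opens to the butenolide without touching the quaternary centre.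

Step 10
Reactants: 15 (5S)-5-[(2S,11E)-12-iodo-2-(triethylsilyloxy)dodec-11-en-1-yl]-5-methylfuran-2(5H)-one
Product: 17 (5S)-5-[(11E)-12-iodo-2-oxododec-11-en-1-yl]-5-methylfuran-2(5H)-one, via hydroxy butenolide 16 (not isolated)
Conditions: HF·pyridine, THF, 0 °C; then Dess–Martin periodinane, NaHCO3, CH2Cl2, 0 → 25 °C
Reagents that add atoms: none
Why: Desilylation followed at once by Dess–Martin oxidation erases the temporary carbinol stereocentre, the alcohol being oxidised before it can add back to the butenolide.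

Step 11
Reactants: 17 (5S)-5-[(11E)-12-iodo-2-oxododec-11-en-1-yl]-5-methylfuran-2(5H)-one
Product: 19 (4aS,7aS)-3-[(9E)-10-iododec-9-en-1-yl]-3-methoxy-4a-methyltetrahydrofuro[3,2-c][1,2]dioxin-6(3H)-one (both C3 epimers), via methoxy hydroperoxide 18 (not isolated)
Conditions: urea·H2O2, Sc(OTf)3 (cat.), MeOH, 25 °C; evaporation; then Et2NH (cat.), CF3CH2OH, 25 °C
Reagents that add atoms: urea–hydrogen peroxide, NC(N)=O.OO; methanol, CO
Why: Acid-catalysed perketalisation of the ketone followed by amine-catalysed intramolecular oxa-Michael addition of the hydroperoxide (6-exo-trig) closes the 1,2-dioxane, delivery from the tether on C4a forcing the new C7a–O bond cis to it, while the configuration of the ketal carbon is irrelevant.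

Step 12
Reactants: 19 (4aS,7aS)-3-[(9E)-10-iododec-9-en-1-yl]-3-methoxy-4a-methyltetrahydrofuro[3,2-c][1,2]dioxin-6(3H)-one
Product: 21 (3S,4aS,7aS)-3-[(9E)-10-iododec-9-en-1-yl]-3,4a-dimethyltetrahydrofuro[3,2-c][1,2]dioxin-6(3H)-one, via peroxycarbenium triflate 20 (not isolated)
Conditions: Me3Al (3 equiv), TMSOTf (0.2 equiv), CH2Cl2, −78 °C
Reagents that add atoms: trimethylaluminium, C[Al](C)C
Why: Proposed new method: TMSOTf should ionise the methoxy group to a six-membered peroxycarbenium ion that prefers the half-chair with the lactone oxygen on C4a pseudoaxial and the C4a methyl pseudoequatorial, and Me3Al should transfer methyl along the axial trajectory that leads directly to the chair, placing the new methyl cis to the lactone oxygen and the chain equatorial (3S); the closest known reaction types are the Lewis-acid substitution of 3-alkoxy-1,2-dioxanes and 1,2-dioxolanes by allylsilanes, silyl enol ethers and Et3SiH through peroxycarbenium ions, and the Me3Al/TMSOTf methylation of cyclic ketals.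

Step 13
Reactants: 22 (2E)-pent-2-enal
Product: 23 (1E,3E)-1-iodohexa-1,3-diene
Conditions: CrCl2, CHI3, THF, 0 °C
Reagents that add atoms: iodoform, IC(I)I
Why: Takai olefination of the enal gives the new (E) double bond and keeps the existing one.

Step 14
Reactants: 23 (1E,3E)-1-iodohexa-1,3-diene
Product: 25 tributyl[(1E,3E)-hexa-1,3-dien-1-yl]stannane, via dienyllithium 24 (not isolated)
Conditions: tBuLi (2 equiv), Et2O, −78 °C; then Bu3SnCl, −78 → 0 °C
Reagents that add atoms: tributyltin chloride, CCCC[Sn](Cl)(CCCC)CCCC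
Why: Iodine–lithium exchange and stannylation both proceed with retention of alkene geometry.

Step 15
Reactants: 21 (3S,4aS,7aS)-3-[(9E)-10-iododec-9-en-1-yl]-3,4a-dimethyltetrahydrofuro[3,2-c][1,2]dioxin-6(3H)-one; 25 tributyl[(1E,3E)-hexa-1,3-dien-1-yl]stannane
Product: 26 (3S,4aS,7aS)-3-[(9E,11E,13E)-hexadeca-9,11,13-trien-1-yl]-3,4a-dimethyltetrahydrofuro[3,2-c][1,2]dioxin-6(3H)-one
Conditions: Pd2(dba)3 (dba = dibenzylideneacetone), AsPh3, NMP, 25 °C, dark
Reagents that add atoms: none
Why: Stille coupling (oxidative addition of the vinyl iodide to zerovalent palladium, transmetalation, reductive elimination) retains all alkene geometries, and the phosphine-free, neutral, room-temperature conditions have precedent for tolerating dialkyl peroxides and should spare the lactone.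

**Compound list**

1 | undec-10-enal | C=CCCCCCCCCC=O | starting material
2 | (1E)-1-iodododeca-1,11-diene | I/C=C/CCCCCCCCC=C | intermediate
3 | rac-2-[(9E)-10-iododec-9-en-1-yl]oxirane | I/C=C/CCCCCCCCC1CO1 | intermediate
4 | (2S)-2-[(9E)-10-iododec-9-en-1-yl]oxirane | I/C=C/CCCCCCCC[C@H]1CO1 | intermediate
5 | tert-butyl propanoate | CCC(=O)OC(C)(C)C | starting material
6 | lithium 1-tert-butoxyprop-1-en-1-olate (lithium ester enolate) | [Li]OC(=CC)OC(C)(C)C | intermediate (not isolated)
7 | diethylaluminium 1-tert-butoxyprop-1-en-1-olate (aluminium ester enolate) | CC[Al](CC)OC(=CC)OC(C)(C)C | intermediate (not isolated)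
8 | tert-butyl (2RS,4S,13E)-4-hydroxy-14-iodo-2-methyltetradec-13-enoate | CC(C[C@@H](O)CCCCCCCC/C=C/I)C(=O)OC(C)(C)C | intermediate
9 | tert-butyl (2RS,4S,13E)-4-(ethenyloxy)-14-iodo-2-methyltetradec-13-enoate | CC(C[C@@H](OC=C)CCCCCCCC/C=C/I)C(=O)OC(C)(C)C | intermediate
10 | potassium (2RS,4S,13E)-4-(ethenyloxy)-14-iodo-2-methyltetradec-13-enoate | CC(C[C@@H](OC=C)CCCCCCCC/C=C/I)C(=O)[O-].[K+] | intermediate
11 | 2-{[(2RS,4S,13E)-4-(ethenyloxy)-14-iodo-2-methyltetradec-13-enoyl]oxy}-1-methylpyridinium iodide | CC(C[C@@H](OC=C)CCCCCCCC/C=C/I)C(=O)Oc1cccc[n+]1C.[I-] | intermediate (not isolated)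
12 | (4S,13E)-4-(ethenyloxy)-14-iodo-2-methyltetradeca-1,13-dien-1-one (ketene) | CC(C[C@@H](OC=C)CCCCCCCC/C=C/I)=C=O | intermediate (not isolated)
13 | (1S,3S,5S)-3-[(9E)-10-iododec-9-en-1-yl]-5-methyl-2-oxabicyclo[3.2.0]heptan-6-one | I/C=C/CCCCCCCC[C@H]1C[C@]2(C)C(=O)C[C@@H]2O1 | intermediate
14 | (3aS,5S,6aS)-5-[(9E)-10-iododec-9-en-1-yl]-6a-methyltetrahydrofuro[3,2-b]furan-2(3H)-one | I/C=C/CCCCCCCC[C@H]1C[C@]2(C)OC(=O)C[C@@H]2O1 | intermediate
15 | (5S)-5-[(2S,11E)-12-iodo-2-(triethylsilyloxy)dodec-11-en-1-yl]-5-methylfuran-2(5H)-one | C[C@@]1(C[C@@H](O[Si](CC)(CC)CC)CCCCCCCC/C=C/I)OC(=O)C=C1 | intermediate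
16 | (5S)-5-[(2S,11E)-2-hydroxy-12-iodododec-11-en-1-yl]-5-methylfuran-2(5H)-one | C[C@@]1(C[C@@H](O)CCCCCCCC/C=C/I)OC(=O)C=C1 | intermediate (not isolated)
17 | (5S)-5-[(11E)-12-iodo-2-oxododec-11-en-1-yl]-5-methylfuran-2(5H)-one | C[C@@]1(CC(=O)CCCCCCCC/C=C/I)OC(=O)C=C1 | intermediate
18 | (5S)-5-[(11E)-2-hydroperoxy-12-iodo-2-methoxydodec-11-en-1-yl]-5-methylfuran-2(5H)-one | C[C@@]1(CC(OC)(OO)CCCCCCCC/C=C/I)OC(=O)C=C1 | intermediate (not isolated)
19 | (4aS,7aS)-3-[(9E)-10-iododec-9-en-1-yl]-3-methoxy-4a-methyltetrahydrofuro[3,2-c][1,2]dioxin-6(3H)-one (both C3 epimers) | COC1(CCCCCCCC/C=C/I)C[C@]2(C)OC(=O)C[C@@H]2OO1 | intermediate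
20 | (4aS,7aS)-3-[(9E)-10-iododec-9-en-1-yl]-4a-methyl-6-oxo-4,4a,7,7a-tetrahydro-6H-furo[3,2-c][1,2]dioxin-2-ium trifluoromethanesulfonate (peroxycarbenium ion pair) | I/C=C/CCCCCCCCC1=[O+]O[C@H]2CC(=O)O[C@@]2(C)C1.[O-]S(=O)(=O)C(F)(F)F | intermediate (not isolated)
21 | (3S,4aS,7aS)-3-[(9E)-10-iododec-9-en-1-yl]-3,4a-dimethyltetrahydrofuro[3,2-c][1,2]dioxin-6(3H)-one | I/C=C/CCCCCCCC[C@@]1(C)C[C@]2(C)OC(=O)C[C@@H]2OO1 | intermediate
22 | (2E)-pent-2-enal | CC/C=C/C=O | starting material
23 | (1E,3E)-1-iodohexa-1,3-diene | CC/C=C/C=C/I | intermediate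
24 | (1E,3E)-hexa-1,3-dien-1-yllithium | CC/C=C/C=C/[Li] | intermediate (not isolated)
25 | tributyl[(1E,3E)-hexa-1,3-dien-1-yl]stannane | CC/C=C/C=C/[Sn](CCCC)(CCCC)CCCC | intermediate
26 | (3S,4aS,7aS)-3-[(9E,11E,13E)-hexadeca-9,11,13-trien-1-yl]-3,4a-dimethyltetrahydrofuro[3,2-c][1,2]dioxin-6(3H)-one | CC/C=C/C=C/C=C/CCCCCCCC[C@@]1(C)C[C@]2(C)OC(=O)C[C@@H]2OO1 | target

**Step count**

Total: 15 steps. Longest linear sequence: 13 steps (steps 1 to 12, then step 15).

**Steps most likely to fail**

Step 12 (proposed new method). The Lewis acid may cleave the O–O bond heterolytically (Hock/Criegee-type fragmentation), the peroxycarbenium ion may lose a proton to an unstable enol peroxide, methyl may be transferred to a peroxide oxygen, or the attack may occur on the other face. The fallback uses known chemistry and sets out from 17. Takai–Lombardo methylenation (Zn, CH2Br2, TiCl4) of the ketone should give (5S)-5-[(11E)-12-iodo-2-methylidenedodec-11-en-1-yl]-5-methylfuran-2(5H)-one F1. Mukaiyama–Isayama hydroperoxysilylation (Co(acac)2, O2, Et3SiH) of the 1,1-disubstituted alkene should then give (5S)-5-[(11E)-12-iodo-2-methyl-2-(triethylsilylperoxy)dodec-11-en-1-yl]-5-methylfuran-2(5H)-one F2 as both epimers at the peroxide carbon. Desilylation (Bu4NF) and oxa-Michael cyclisation (Et2NH, CF3CH2OH) should give 21 together with its epimer (3R,4aS,7aS)-3-[(9E)-10-iododec-9-en-1-yl]-3,4a-dimethyltetrahydrofuro[3,2-c][1,2]dioxin-6(3H)-one F3, which must be separated by chromatography. The route is rejoined at 21; this fallback gives up stereocontrol at C3.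

Step 7 (key step). Facial discrimination in the ring closure may be insufficient, the ketene may dimerise or oligomerise faster than it cyclises, or the vinyl ether may be lost under the activation conditions. The fallback sets out from 8 and builds the same cyclobutanone by the other [2+2] pairing. Acid-catalysed lactonisation (CF3CO2H) should give (3RS,5S)-5-[(9E)-10-iododec-9-en-1-yl]-3-methyloxolan-2-one F4. Reduction with DIBAL-H should give (3RS,5S)-5-[(9E)-10-iododec-9-en-1-yl]-3-methyloxolan-2-ol F5, and dehydration (MsCl, Et3N, then heat) should give (2S)-2-[(9E)-10-iododec-9-en-1-yl]-4-methyl-2,3-dihydrofuran F6. Cycloaddition of dichloroketene (Cl3CCOCl, Zn–Cu couple, Et2O) on the face anti to the side chain should give (1R,3S,5S)-7,7-dichloro-3-[(9E)-10-iododec-9-en-1-yl]-5-methyl-2-oxabicyclo[3.2.0]heptan-6-one F7, and reductive dechlorination (Zn, NH4Cl, MeOH) returns to 13.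

Step 11. The lactone oxygen may be eliminated from the β-acyloxy ketone (E1cB ring opening) before the ketone is masked, the geminal dihydroperoxide may form in place of the methoxy hydroperoxide, or peroxide may add intermolecularly to the butenolide. The fallback sets out from 17 and brings in the peroxide by exchange on a preformed, non-enolisable ketal. Ketalisation (HC(OMe)3, MeOH, pyridinium p-toluenesulfonate) should give (5S)-5-[(11E)-12-iodo-2,2-dimethoxydodec-11-en-1-yl]-5-methylfuran-2(5H)-one F8. Acid-catalysed exchange of one methoxy group with anhydrous ethereal H2O2 (camphorsulfonic acid, cat.) should give 18, where the route is rejoined and cyclisation with Et2NH in CF3CH2OH gives 19.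

Further compounds
F1 | step 12 | (5S)-5-[(11E)-12-iodo-2-methylidenedodec-11-en-1-yl]-5-methylfuran-2(5H)-one | C[C@@]1(CC(=C)CCCCCCCC/C=C/I)OC(=O)C=C1
F2 | step 12 | (5S)-5-[(11E)-12-iodo-2-methyl-2-(triethylsilylperoxy)dodec-11-en-1-yl]-5-methylfuran-2(5H)-one (both epimers at the peroxide carbon) | C[C@@]1(CC(C)(OO[Si](CC)(CC)CC)CCCCCCCC/C=C/I)OC(=O)C=C1
F3 | step 12 | (3R,4aS,7aS)-3-[(9E)-10-iododec-9-en-1-yl]-3,4a-dimethyltetrahydrofuro[3,2-c][1,2]dioxin-6(3H)-one | I/C=C/CCCCCCCC[C@]1(C)C[C@]2(C)OC(=O)C[C@@H]2OO1
F4 | step 7 | (3RS,5S)-5-[(9E)-10-iododec-9-en-1-yl]-3-methyloxolan-2-one | CC1C[C@H](CCCCCCCC/C=C/I)OC1=O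
F5 | step 7 | (3RS,5S)-5-[(9E)-10-iododec-9-en-1-yl]-3-methyloxolan-2-ol | CC1C[C@H](CCCCCCCC/C=C/I)OC1O
F6 | step 7 | (2S)-2-[(9E)-10-iododec-9-en-1-yl]-4-methyl-2,3-dihydrofuran | CC1=CO[C@@H](CCCCCCCC/C=C/I)C1
F7 | step 7 | (1R,3S,5S)-7,7-dichloro-3-[(9E)-10-iododec-9-en-1-yl]-5-methyl-2-oxabicyclo[3.2.0]heptan-6-one | I/C=C/CCCCCCCC[C@H]1C[C@]2(C)C(=O)C(Cl)(Cl)[C@@H]2O1
F8 | step 11 | (5S)-5-[(11E)-12-iodo-2,2-dimethoxydodec-11-en-1-yl]-5-methylfuran-2(5H)-one | C[C@@]1(CC(OC)(OC)CCCCCCCC/C=C/I)OC(=O)C=C1
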